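The route rests on disconnecting the bond between C6, the quaternary peroxide carbon of the 1,2-dioxane ring, and the first CH2 of the side chain. C6 is a masked ketal carbon: ring oxygen O1 can stabilise a cation there, and the C3 stereocentre across the ring can steer a nucleophile. The key step ionises a 6-methoxy-6-methyl-1,2-dioxane, used as both C6 epimers, to one planar peroxycarbenium ion and adds the complete cyclohexenone fragment as an alkynylstannane. One operation joins the halves and sets C6 stereoconvergently. The precursor has C≡C where the target has CH2CH2; diimide corrects this. An Evans aldol sets C2 and C3.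

Key step: step 10

Remark: atoms are numbered as in the target: dioxane O1, O2, C3 (bears the side chain), C4, C5, C6 (quaternary); C2 is the α-carbon of the side chain. Descriptors at C2 and C6 change in some intermediates only because substituent priorities change; the spatial arrangement stays the same. The three starting materials 1, 3 and 11 and the Grignard solution 12 are taken as catalogue items.

Step 1
Reactants: 1 4-methylpent-4-en-1-ol
Product: 2 4-methylpent-4-enal
Conditions: TEMPO (10 mol %), PhI(OAc)2 (1.1 equiv), CH2Cl2, rt; used as a solution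
Reagents that add atoms: none
Why: Oxoammonium (TEMPO) oxidation of a primary alcohol stops at the aldehyde and leaves the 1,1-disubstituted alkene untouched; no stereocentre is involved.

Step 2
Reactants: 3 (4R)-4-benzyl-3-propanoyl-1,3-oxazolidin-2-one; 2 4-methylpent-4-enal
Product: 5 (4R)-4-benzyl-3-[(2R,3S)-3-hydroxy-2,6-dimethylhept-6-enoyl]-1,3-oxazolidin-2-one, via dibutylboron Z-enolate 4 (not isolated)
Conditions: Bu2BOTf, i-Pr2NEt, CH2Cl2, 0 °C; then 2, −78 to 0 °C; pH 7 buffer, MeOH, 30% H2O2
Reagents that add atoms: none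
Why: Evans syn aldol reaction: Z-enolate 4 reacts through a Zimmerman–Traxler chair in which the benzyl group of the R auxiliary shields one enolate face, which should set C2 (R) and C3 (S) as the syn pair.

Step 3
Reactants: 5 (4R)-4-benzyl-3-[(2R,3S)-3-hydroxy-2,6-dimethylhept-6-enoyl]-1,3-oxazolidin-2-one
Product: 6 (2S,3S)-2,6-dimethylhept-6-ene-1,3-diol
Conditions: LiBH4, MeOH (1 equiv), Et2O, 0 °C
Reagents that add atoms: none
Why: Reductive cleavage of the N-acyl oxazolidinone by hydride attack at the exocyclic carbonyl frees the primary alcohol and the recoverable auxiliary without touching the two stereocentres.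

Step 4
Reactants: 6 (2S,3S)-2,6-dimethylhept-6-ene-1,3-diol
Product: 7 (2S,3S)-1-[(tert-butyldiphenylsilyl)oxy]-2,6-dimethylhept-6-en-3-ol
Conditions: TBDPSCl (1.05 equiv), imidazole, CH2Cl2, 0 °C
Reagents that add atoms: tert-butyl(chloro)diphenylsilane, CC(C)(C)[Si](Cl)(c1ccccc1)c1ccccc1
Why: Silyl ether formation with the bulky chlorosilane should be selective for the primary hydroxyl over the hindered secondary one (steric differentiation).

Step 5
Reactants: 7 (2S,3S)-1-[(tert-butyldiphenylsilyl)oxy]-2,6-dimethylhept-6-en-3-ol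
Product: 8 (2S,3S)-1-[(tert-butyldiphenylsilyl)oxy]-2,6-dimethylhept-6-en-3-yl methanesulfonate
Conditions: MsCl, Et3N, CH2Cl2, 0 °C
Reagents that add atoms: methanesulfonyl chloride, CS(=O)(=O)Cl
Why: O-Sulfonylation of the secondary alcohol changes only the O–H bond, so C3 keeps its configuration and gains the leaving group for the later inversion.

Step 6
Reactants: 8 (2S,3S)-1-[(tert-butyldiphenylsilyl)oxy]-2,6-dimethylhept-6-en-3-yl methanesulfonate
Product: 10 tert-butyl{(2S)-2-[(3R)-6-methoxy-6-methyl-1,2-dioxan-3-yl]propoxy}diphenylsilane (both C6 epimers), via hydroperoxy ketal 9 (not isolated)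
Conditions: O3, CH2Cl2/MeOH (4:1), NaHCO3, −78 °C; N2 purge, evaporation below 20 °C; then KOtBu, 18-crown-6 (cat.), THF, 0 °C
Reagents that add atoms: ozone, [O-][O+]=O; methanol, CO
Why: Ozonolysis in methanol (Criegee cleavage) gives the ketone-derived carbonyl oxide, which methanol traps as hydroperoxy ketal 9, and its peroxide anion then displaces the mesylate in a 6-exo-tet SN2 ring closure (intramolecular peroxide alkylation) with inversion at C3, which should set the 3R configuration while C6 forms as both epimers.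

Step 7
Reactants: 11 2,6,6-trimethylcyclohex-2-en-1-one; 12 ethynylmagnesium bromide
Product: 13 1-ethynyl-2,6,6-trimethylcyclohex-2-en-1-ol (racemic)
Conditions: THF, 0 °C to rt; aq. NH4Cl
Reagents that add atoms: none
Why: Grignard 1,2-addition of the small, hard alkynyl nucleophile to the hindered enone carbonyl should give the tertiary allylic alcohol as a racemate, whose stereocentre is erased in step 8.

Step 8
Reactants: 13 1-ethynyl-2,6,6-trimethylcyclohex-2-en-1-ol
Product: 14 3-ethynyl-2,4,4-trimethylcyclohex-2-en-1-one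
Conditions: pyridinium chlorochromate (2 equiv), 4 Å molecular sieves, CH2Cl2, rt
Reagents that add atoms: pyridinium chlorochromate, [O-][Cr](=O)(=O)Cl.c1cc[nH+]cc1
Why: Babler–Dauben oxidative transposition: the tertiary allylic chromate ester undergoes a [3,3]-sigmatropic shift and is oxidised to the transposed enone, which leaves the ethynyl group on the β-carbon next to the gem-dimethyl group.

Step 9
Reactants: 14 3-ethynyl-2,4,4-trimethylcyclohex-2-en-1-one
Product: 15 2,4,4-trimethyl-3-[(tributylstannyl)ethynyl]cyclohex-2-en-1-one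
Conditions: Bu3SnOMe (1.1 equiv), ZnBr2 (5 mol %), THF, rt; volatiles removed in vacuo
Reagents that add atoms: tributyltin methoxide, CCCC[Sn](CCCC)(CCCC)OC
Why: ZnBr2-catalysed C–H stannylation of the terminal alkyne (zinc acetylide formation, then transmetalation to tin, with methanol as the only by-product) needs no strong base and should therefore tolerate the enolisable enone.

Step 10
Reactants: 10 tert-butyl{(2S)-2-[(3R)-6-methoxy-6-methyl-1,2-dioxan-3-yl]propoxy}diphenylsilane (both C6 epimers); 15 2,4,4-trimethyl-3-[(tributylstannyl)ethynyl]cyclohex-2-en-1-one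
Product: 17 3-{[(3R,6S)-3-[(2S)-1-(tert-butyldiphenylsilyloxy)propan-2-yl]-6-methyl-1,2-dioxan-6-yl]ethynyl}-2,4,4-trimethylcyclohex-2-en-1-one (alkynyl group cis to the C3 side chain), via peroxycarbenium triflate 16 (not isolated)
Conditions: 15 (1.5 equiv), TMSOTf (1.2 equiv), CH2Cl2, −78 to −40 °C; Et3N, then aq. NaHCO3 and aq. KF
Reagents that add atoms: none
Why: Proposed new method: TMSOTf removes the methoxy group from either C6 epimer of ketal 10 and gives the same planar cyclic peroxycarbenium ion 16 (C6=O1+), which stannane 15 attacks at its tin-bearing carbon (ipso electrophilic substitution through a β-stannyl vinyl cation, then loss of Bu3Sn+), forming the C6–C(sp) bond. The closest known reaction types are the Lewis acid-mediated Hosomi–Sakurai and Mukaiyama-type additions of allylsilanes and silyl enol ethers to peroxycarbenium ions from cyclic peroxyketals, and the alkynylation of oxocarbenium ions from mixed acetals with tin acetylides. No ring is closed. The new stereocentre C6 is controlled by the C3 stereocentre: the half-chair cation places the C3 side chain pseudoequatorial and the nucleophile adds along the axial trajectory that leads directly to a chair, so the alkynyl group should end up axial and cis to the C3 side chain with the methyl group equatorial, which is the arrangement of the target (descriptor 6S here, 6R after reduction). The step needs facial selectivity at C6 and ionisation of the C–OMe bond without O–O cleavage; the first is secured by the slim, rod-shaped sp nucleophile that tolerates axial approach to a fully substituted carbon, the second by the low temperature and the better leaving ability of the silylated methoxy group. Because both ketal epimers funnel into one cation, the step is stereoconvergent.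

Step 11
Reactants: 17 3-{[(3R,6S)-3-[(2S)-1-(tert-butyldiphenylsilyloxy)propan-2-yl]-6-methyl-1,2-dioxan-6-yl]ethynyl}-2,4,4-trimethylcyclohex-2-en-1-one
Product: 19 3-{2-[(3R,6R)-3-[(2S)-1-(tert-butyldiphenylsilyloxy)propan-2-yl]-6-methyl-1,2-dioxan-6-yl]ethyl}-2,4,4-trimethylcyclohex-2-en-1-one, via Z-alkene 18 (not isolated)
Conditions: potassium azodicarboxylate (KO2CN=NCO2K, large excess in portions), AcOH, CH2Cl2/MeOH, 0 °C to rt
Reagents that add atoms: none
Why: Diimide reduction: concerted syn transfer of H2 from HN=NH should saturate the triple bond through Z-alkene 18, while the O–O bond, the ketone and the tetrasubstituted electron-poor enone C=C are not attacked by this reagent and no stereocentre is touched.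

Step 12
Reactants: 19 3-{2-[(3R,6R)-3-[(2S)-1-(tert-butyldiphenylsilyloxy)propan-2-yl]-6-methyl-1,2-dioxan-6-yl]ethyl}-2,4,4-trimethylcyclohex-2-en-1-one
Product: 20 3-{2-[(3R,6R)-3-[(2S)-1-hydroxypropan-2-yl]-6-methyl-1,2-dioxan-6-yl]ethyl}-2,4,4-trimethylcyclohex-2-en-1-one
Conditions: TBAF, AcOH (1:1), THF, 0 °C to rt
Reagents that add atoms: none
Why: Fluoride-induced desilylation (formation of the strong Si–F bond) frees the primary alcohol, and the acetic acid buffer should suppress base-induced Kornblum–DeLaMare cleavage of the peroxide at C3–H.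

Step 13
Reactants: 20 3-{2-[(3R,6R)-3-[(2S)-1-hydroxypropan-2-yl]-6-methyl-1,2-dioxan-6-yl]ethyl}-2,4,4-trimethylcyclohex-2-en-1-one
Product: 22 (2R)-2-{(3R,6R)-6-methyl-6-[2-(2,6,6-trimethyl-3-oxocyclohex-1-en-1-yl)ethyl]-1,2-dioxan-3-yl}propanoic acid, via peroxy aldehyde 21 (not isolated)
Conditions: TEMPO (20 mol %), PhI(OAc)2 (2.5 equiv), MeCN/H2O (1:1), rt
Reagents that add atoms: water, O
Why: Oxoammonium (TEMPO) oxidation in aqueous acetonitrile takes the primary alcohol through aldehyde 21 and its hydrate to the acid under near-neutral conditions, which should avoid epimerisation at C2 and β-elimination of the peroxide.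

Step 14
Reactants: 22 (2R)-2-{(3R,6R)-6-methyl-6-[2-(2,6,6-trimethyl-3-oxocyclohex-1-en-1-yl)ethyl]-1,2-dioxan-3-yl}propanoic acid
Product: 23 methyl (2R)-2-{(3R,6R)-6-methyl-6-[2-(2,6,6-trimethyl-3-oxocyclohex-1-en-1-yl)ethyl]-1,2-dioxan-3-yl}propanoate (diacarperoxide A)
Conditions: TMSCHN2, toluene/MeOH (3:1), 0 °C
Reagents that add atoms: (trimethylsilyl)diazomethane, C[Si](C)(C)C=[N+]=[N-]
Why: Esterification with (trimethylsilyl)diazomethane in methanol (O-methylation of the carboxylic acid) is neutral and should leave the C2 stereocentre, the peroxide and the enone untouched.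

Compound list
1 | 4-methylpent-4-en-1-ol | CC(=C)CCCO | starting material
2 | 4-methylpent-4-enal | CC(=C)CCC=O | intermediate
3 | (4R)-4-benzyl-3-propanoyl-1,3-oxazolidin-2-one | CCC(=O)N1[C@H](Cc2ccccc2)COC1=O | starting material
4 | (4R)-4-benzyl-3-[(1Z)-1-(dibutylboranyloxy)prop-1-en-1-yl]-1,3-oxazolidin-2-one | CCCCB(CCCC)O/C(=C\C)N1[C@H](Cc2ccccc2)COC1=O | intermediate
5 | (4R)-4-benzyl-3-[(2R,3S)-3-hydroxy-2,6-dimethylhept-6-enoyl]-1,3-oxazolidin-2-one | CC(=C)CC[C@H](O)[C@@H](C)C(=O)N1[C@H](Cc2ccccc2)COC1=O | intermediate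
6 | (2S,3S)-2,6-dimethylhept-6-ene-1,3-diol | CC(=C)CC[C@H](O)[C@@H](C)CO | intermediate
7 | (2S,3S)-1-[(tert-butyldiphenylsilyl)oxy]-2,6-dimethylhept-6-en-3-ol | CC(=C)CC[C@H](O)[C@@H](C)CO[Si](c1ccccc1)(c1ccccc1)C(C)(C)C | intermediate
8 | (2S,3S)-1-[(tert-butyldiphenylsilyl)oxy]-2,6-dimethylhept-6-en-3-yl methanesulfonate | CC(=C)CC[C@H](OS(C)(=O)=O)[C@@H](C)CO[Si](c1ccccc1)(c1ccccc1)C(C)(C)C | intermediate
9 | (2S,3S)-1-[(tert-butyldiphenylsilyl)oxy]-6-hydroperoxy-6-methoxy-2-methylheptan-3-yl methanesulfonate (both C6 epimers) | COC(C)(OO)CC[C@H](OS(C)(=O)=O)[C@@H](C)CO[Si](c1ccccc1)(c1ccccc1)C(C)(C)C | intermediate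
10 | tert-butyl{(2S)-2-[(3R)-6-methoxy-6-methyl-1,2-dioxan-3-yl]propoxy}diphenylsilane (both C6 epimers) | CC(C)(C)[Si](c1ccccc1)(c1ccccc1)OC[C@H](C)[C@H]1CCC(C)(OC)OO1 | intermediate
11 | 2,6,6-trimethylcyclohex-2-en-1-one | CC1=CCCC(C)(C)C1=O | starting material
12 | ethynylmagnesium bromide | C#C[Mg]Br | starting material
13 | 1-ethynyl-2,6,6-trimethylcyclohex-2-en-1-ol (racemic) | CC1=CCCC(C)(C)C1(O)C#C | intermediate
14 | 3-ethynyl-2,4,4-trimethylcyclohex-2-en-1-one | CC1=C(C#C)C(C)(C)CCC1=O | intermediate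
15 | 2,4,4-trimethyl-3-[(tributylstannyl)ethynyl]cyclohex-2-en-1-one | CCCC[Sn](CCCC)(CCCC)C#CC1=C(C)C(=O)CCC1(C)C | intermediate
16 | (3R)-3-[(2S)-1-(tert-butyldiphenylsilyloxy)propan-2-yl]-6-methyl-4,5-dihydro-3H-1,2-dioxin-1-ium trifluoromethanesulfonate | CC(C)(C)[Si](c1ccccc1)(c1ccccc1)OC[C@H](C)[C@H]1CCC(C)=[O+]O1.[O-]S(=O)(=O)C(F)(F)F | intermediate
17 | 3-{[(3R,6S)-3-[(2S)-1-(tert-butyldiphenylsilyloxy)propan-2-yl]-6-methyl-1,2-dioxan-6-yl]ethynyl}-2,4,4-trimethylcyclohex-2-en-1-one | CC(C)(C)[Si](c1ccccc1)(c1ccccc1)OC[C@H](C)[C@H]1CC[C@@](C)(C#CC2=C(C)C(=O)CCC2(C)C)OO1 | intermediate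
18 | 3-{(Z)-2-[(3R,6S)-3-[(2S)-1-(tert-butyldiphenylsilyloxy)propan-2-yl]-6-methyl-1,2-dioxan-6-yl]ethenyl}-2,4,4-trimethylcyclohex-2-en-1-one | CC(C)(C)[Si](c1ccccc1)(c1ccccc1)OC[C@H](C)[C@H]1CC[C@@](C)(/C=C\C2=C(C)C(=O)CCC2(C)C)OO1 | intermediate
19 | 3-{2-[(3R,6R)-3-[(2S)-1-(tert-butyldiphenylsilyloxy)propan-2-yl]-6-methyl-1,2-dioxan-6-yl]ethyl}-2,4,4-trimethylcyclohex-2-en-1-one | CC(C)(C)[Si](c1ccccc1)(c1ccccc1)OC[C@H](C)[C@H]1CC[C@@](C)(CCC2=C(C)C(=O)CCC2(C)C)OO1 | intermediate
20 | 3-{2-[(3R,6R)-3-[(2S)-1-hydroxypropan-2-yl]-6-methyl-1,2-dioxan-6-yl]ethyl}-2,4,4-trimethylcyclohex-2-en-1-one | OC[C@H](C)[C@H]1CC[C@@](C)(CCC2=C(C)C(=O)CCC2(C)C)OO1 | intermediate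
21 | (2R)-2-{(3R,6R)-6-methyl-6-[2-(2,6,6-trimethyl-3-oxocyclohex-1-en-1-yl)ethyl]-1,2-dioxan-3-yl}propanal | O=C[C@H](C)[C@H]1CC[C@@](C)(CCC2=C(C)C(=O)CCC2(C)C)OO1 | intermediate
22 | (2R)-2-{(3R,6R)-6-methyl-6-[2-(2,6,6-trimethyl-3-oxocyclohex-1-en-1-yl)ethyl]-1,2-dioxan-3-yl}propanoic acid | OC(=O)[C@H](C)[C@H]1CC[C@@](C)(CCC2=C(C)C(=O)CCC2(C)C)OO1 | intermediate
23 | methyl (2R)-2-{(3R,6R)-6-methyl-6-[2-(2,6,6-trimethyl-3-oxocyclohex-1-en-1-yl)ethyl]-1,2-dioxan-3-yl}propanoate (diacarperoxide A) | COC(=O)[C@H](C)[C@H]1CC[C@@](C)(CCC2=C(C)C(=O)CCC2(C)C)OO1 | target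

Total step count: 14. Longest linear sequence: 11 steps (steps 1–6, then 10–14); the cyclohexenone branch (steps 7–9) has 3 steps.

Steps most likely to fail

1. Step 10. The electron-poor alkynylstannane may add too slowly, so that the peroxycarbenium ion decays by proton loss or O–O heterolysis before the C–C bond forms; facial selectivity at C6 could also be incomplete. The fallback uses known chemistry only and makes the C6–CH2 linkage as a C=C bond before the peroxide exists. It sets out from mesylate 8, with enone 11 as the source of the ring partner, and comes back at 19. Allylmagnesium bromide should add to 11 to give 1-allyl-2,6,6-trimethylcyclohex-2-en-1-ol F1, which pyridinium chlorochromate should transpose to 3-allyl-2,4,4-trimethylcyclohex-2-en-1-one F2. Cross-metathesis of F2 with the 1,1-disubstituted alkene of 8 (second-generation Hoveyda–Grubbs catalyst, CH2Cl2, 40 °C) should give the trisubstituted alkene F3 as an E/Z mixture. Isayama–Mukaiyama peroxidation (Co(acac)2, O2, Et3SiH) should place a triethylsilylperoxy group on the tertiary carbon C6 to give the silyl peroxide F4. TBAF should free the tertiary hydroperoxide F5, which KOtBu/18-crown-6 should close by the same 6-exo displacement as in step 6 to give 19 and its C6 epimer F6, separated by chromatography. This detour gives up the stereocontrol at C6 and makes step 11 unnecessary.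

2. Step 11. Hydrogen transfer to the hindered internal triple bond, flanked by a quaternary carbon and a fully substituted ring carbon, may stall at the alkene stage. The fallback replaces stoichiometric transfer from diimide by heterogeneous catalytic hydrogenation: 17 is stirred under H2 (1 atm) over palladium on carbon (Pd/C) in EtOAc at 0 °C and the reaction is stopped after two equivalents of H2, before the O–O bond or the tetrasubstituted enone react. It sets out from 17, comes back at 19 and makes no new compound.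

3. Step 6. The basic peroxide anion may eliminate the mesylate, and displacement at the branched secondary carbon may be slow. The fallback activates C3 as an oxetane and closes the ring under Lewis acid instead of base. It sets out from diol 6 and comes back at 10. One-pot activation and closure (n-BuLi, TsCl, then n-BuLi, THF, 0 to 60 °C) should give, through the primary monotosylate F7, the cis-oxetane (2S,3S)-3-methyl-2-(3-methylbut-3-en-1-yl)oxetane F8. Ozonolysis in CH2Cl2/MeOH should give the hydroperoxy ketal F9. Its OOH group should open the activated oxetane (Yb(OTf)3 cat., CH2Cl2, 0 °C) at the secondary carbon in a 6-exo mode with inversion to give the alcohol (2S)-2-[(3R)-6-methoxy-6-methyl-1,2-dioxan-3-yl]propan-1-ol F10. Silylation (TBDPSCl, imidazole) returns 10.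

Further compounds
F1 | step 10 | 1-allyl-2,6,6-trimethylcyclohex-2-en-1-ol (racemic) | CC1=CCCC(C)(C)C1(O)CC=C
F2 | step 10 | 3-allyl-2,4,4-trimethylcyclohex-2-en-1-one | CC1=C(CC=C)C(C)(C)CCC1=O
F3 | step 10 | (2S,3S)-1-[(tert-butyldiphenylsilyl)oxy]-2,6-dimethyl-8-(2,6,6-trimethyl-3-oxocyclohex-1-en-1-yl)oct-6-en-3-yl methanesulfonate (E/Z mixture) | CC(=CCC1=C(C)C(=O)CCC1(C)C)CC[C@H](OS(C)(=O)=O)[C@@H](C)CO[Si](c1ccccc1)(c1ccccc1)C(C)(C)C
F4 | step 10 | (2S,3S)-1-[(tert-butyldiphenylsilyl)oxy]-2,6-dimethyl-6-[(triethylsilyl)peroxy]-8-(2,6,6-trimethyl-3-oxocyclohex-1-en-1-yl)octan-3-yl methanesulfonate (both C6 epimers) | CC(CCC1=C(C)C(=O)CCC1(C)C)(OO[Si](CC)(CC)CC)CC[C@H](OS(C)(=O)=O)[C@@H](C)CO[Si](c1ccccc1)(c1ccccc1)C(C)(C)C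
F5 | step 10 | (2S,3S)-1-[(tert-butyldiphenylsilyl)oxy]-6-hydroperoxy-2,6-dimethyl-8-(2,6,6-trimethyl-3-oxocyclohex-1-en-1-yl)octan-3-yl methanesulfonate (both C6 epimers) | CC(CCC1=C(C)C(=O)CCC1(C)C)(OO)CC[C@H](OS(C)(=O)=O)[C@@H](C)CO[Si](c1ccccc1)(c1ccccc1)C(C)(C)C
F6 | step 10 | 3-{2-[(3R,6S)-3-[(2S)-1-(tert-butyldiphenylsilyloxy)propan-2-yl]-6-methyl-1,2-dioxan-6-yl]ethyl}-2,4,4-trimethylcyclohex-2-en-1-one (C6 epimer of 19) | CC(C)(C)[Si](c1ccccc1)(c1ccccc1)OC[C@H](C)[C@H]1CC[C@](C)(CCC2=C(C)C(=O)CCC2(C)C)OO1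
F0 | step 11 | none | none
F7 | step 6 | (2S,3S)-3-hydroxy-2,6-dimethylhept-6-en-1-yl 4-methylbenzenesulfonate | CC(=C)CC[C@H](O)[C@@H](C)COS(=O)(=O)c1ccc(C)cc1
F8 | step 6 | (2S,3S)-3-methyl-2-(3-methylbut-3-en-1-yl)oxetane | CC(=C)CC[C@@H]1OC[C@@H]1C
F9 | step 6 | (2S,3S)-2-(3-hydroperoxy-3-methoxybutyl)-3-methyloxetane (both epimers at the ketal carbon) | COC(C)(OO)CC[C@@H]1OC[C@@H]1C
F10 | step 6 | (2S)-2-[(3R)-6-methoxy-6-methyl-1,2-dioxan-3-yl]propan-1-ol (both C6 epimers) | OC[C@H](C)[C@H]1CCC(C)(OC)OO1
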